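The numbers of this flask stand for no real mixture; the rest is arithmetic.

With no substrate in a flask, the easy step is the one that remains: free catalyst turns target into over-reaction product, while added ligand holds part of the catalyst as idle complex.

    substrate + free catalyst ⇌ catalyst intermediate A (K1 = 40.0 M⁻¹, k1 = 1380 M⁻¹ s⁻¹)
    catalyst intermediate A ⇌ catalyst intermediate B (K2 = 15.5, k2 = 1.90 s⁻¹)
    catalyst intermediate B → free catalyst + target (k3 = 2.78 s⁻¹)
    free catalyst + target → free catalyst + over-reaction product (k4 = 2.64 M⁻¹ s⁻¹)
    2 substrate → homo dimer (k5 = 0.00153 M⁻¹ s⁻¹)
    free catalyst + added ligand ⇌ idle complex, settled at all times (K6 = 710 M⁻¹)

One charge goes through four set-ups: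

| flask | substrate | free catalyst | added ligand | time | remark |
|---|---|---|---|---|---|
| dusk | 0.19 M | 0.05 mol% | 0.55 mM | 50 min | everything together in a closed stirred flask, run for 50 min |
| noon | 0.19 M | 0.05 mol% | 0.55 mM |  | a single well-mixed tank run continuously and read at steady state, 50 min in it on average |
| dawn | 0.19 M | 0.05 mol% | 0.55 mM | 50 min | plug flow through a tube for 50 min, no back-mixing |
| winter | 0.19 M (fed, over 40.0 min) | 0.05 mol% | 0.55 mM | 50 min | a stirred flask in which substrate is dosed at a steady rate over 40.0 min without added volume, worked up at 50 min |
- the set-up with the highest amount of target at the outlet or at the end, in percent of the substrate put in ("none" if the first two lie within 2 percentage points) (dusk / noon / dawn / winter / none)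
- amount of target at the outlet or at the end, in percent of the substrate put in, dusk
- amount of target at the outlet or at the end, in percent of the substrate put in, noon
- amount of target at the outlet or at the end, in percent of the substrate put in, dawn
- amount of target at the outlet or at the end, in percent of the substrate put in, winter
- percentages count the substrate that a species holds: one homo dimer counts as two
- a step written with two of one species runs at k times the square of its concentration and takes two of it each time
- the stated concentrations are those of everything mixed, before any reaction; amounts are the same in each set-up
- the feed brings no volume worth counting
- run time (dusk): 50 min

The reckoning here goes as far as this tail and names no yield. With free catalyst constant, target decays by a pseudo-first-order law, and its half-life can be reached in two ways. The first takes the catalyst as charged, all of it free: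

half-life = ln 2 / (rate constant of over-reaction × catalyst charged) = 46 min

The second divides the catalyst by the ligand balance first, with binding constant × added ligand = 0.39:

free share = 1 / (1 + 0.39) = 71.9%
half-life = 46 min / 71.9% = 64.0 min

The second half-life is longer than the first. The first way cheats: it counts as free the 28.1% of the catalyst that the balance puts in idle complex. The balance holds added ligand at its charge, and the bound catalyst takes 4.85% of it, a small correction left uncounted. So the tail clock, the half-life of target with substrate absent and the catalyst shared between free catalyst and idle complex, is 64.0 min, and each such span without substrate halves the target.

The forecast names winter as best, with 58% for dusk, 67.5% for noon, 58% for dawn and 80.5% for winter, on the ground that “keeping substrate low wins”.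

The simulation gives winter as best, with 57.6% for dusk, 67.3% for noon, 57.6% for dawn and 80.8% for winter, so the forecast stands within its tolerance on each.

The dusk flask has not come to rest at 50.0 min. Its substrate stands at 0.026% and its homo dimer at 25.1%. At 500 min, ten times the time, dusk homo dimer reads 25.1%, while target has gone from 57.6% to 0.414% and over-reaction product from 17.3% to 74.5%. The tail clock reaches that target figure by hand: the 450 min between hold 7.03 half-lives, which take 57.6% down to 0.442%, beside the simulated 0.414%.

Winter left until 2.0 h starts the same reckoning from 80.8% target and 5.29% substrate: taking that substrate as target, the extra 70.0 min on the clock give 40.4%. That flask reads 40.8% target, with 54.5% as over-reaction product.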